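**Plan**
1. Numbering. Ring A: C1 (CH3), C2 (H), C3 (OH), C4 (CHO), C5 (ether O), C6 (lactone C=O). Ring B is the arene of the chromanone: C5' (CH3), C6' (ether O), C7' (ester O).
2. Retrosynthesis. The lactone O–C(=O) bond is cut while the carbonyl carbon is tied back to the C1 methyl carbon, so the ortho-toluate becomes a benzocyclobutenone. Then follow the C5–O ether bond (SNAr), the C4–CHO bond (ortho-lithiation), and last the two bonds of the four-membered ring, C6–C(=O) and C1–CH2 (aryne plus ketene acetal). Ring B is cut at its aryl–acyl and O–CMe2 bonds.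
3. Forward order. The pyranone ring is built on ring B and a four-membered helper ring on ring A. Formylation, union through the ether bond and unmasking follow. The C7' phenol then opens the helper ring, which gives the seven-membered lactone and the C1 methyl group together.
4. Enabling feature. C1 (methyl) and C6 (acyl) are neighbours in ring A, and C6 is flanked by the heteroatom-bearing C5. This ortho-toluate is the opened form of a benzocyclobutenone made from an aryne C1≡C6 that the C5 substituent polarises. That substituent is fluorine, which later directs the C4 lithiation and leaves in the SNAr. C4 (CHO) lies para to C1 and guides the ring opening.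
5. Stereochemistry. The target has no stereocentre, so none has to be set.

Key step: step 3

Assumption: compounds 1, 4, 6 and 7 are taken as catalogue chemicals.

**Step 1**
Reactants: 1 2-methoxy-6-methylphenol
Product: 3 2-methoxy-6-methylbenzene-1,4-diol, via 2-methoxy-6-methylbenzoquinone 2 (not isolated)
Conditions: (KSO3)2NO (2.2 equiv), KH2PO4, H2O/acetone, 0 °C to rt; extraction into EtOAc; aq Na2S2O4, rt
Reagents that add atoms: potassium nitrosodisulfonate (KSO3)2NO, [K+].[K+].[O]N(S(=O)(=O)[O-])S(=O)(=O)[O-]
Why: Teuber oxidation of a phenol with a free para position should give the para-quinone, whose new oxygen comes from the nitroxyl radical, and dithionite reduction of the extract should give the hydroquinone.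

**Step 2**
Reactants: 3 2-methoxy-6-methylbenzene-1,4-diol; 4 3-methylbut-2-enoic acid
Product: 5 6-hydroxy-7-methoxy-2,2,5-trimethylchroman-4-one
Conditions: 4 (1.1 equiv), P2O5/MeSO3H (1:10 w/w), 70 °C
Reagents that add atoms: none
Why: Friedel–Crafts acylation followed by oxa-Michael closure, the usual one-pot route from phenols to 2,2-dimethylchroman-4-ones, should occur ortho to the unhindered 4-OH and para to OMe (the normal site for a resorcinol-type oxygen pair), while the 1-OH has both ortho positions blocked.

**Step 3**
Reactants: 6 3,5-difluoroanisole; 7 1,1-diethoxyethene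
Product: 10 7,7-diethoxy-5-fluoro-3-methoxybicyclo[4.2.0]octa-1,3,5-triene, via 2,6-difluoro-4-methoxyphenyllithium 8 (not isolated), via 3-fluoro-5-methoxybenzyne 9 (not isolated)
Conditions: n-BuLi (1.05 equiv), THF, −78 °C; then slow cannulation into 7 (4 equiv), THF, 0 °C to rt
Reagents that add atoms: none
Why: n-BuLi removes the proton between the two fluorines of 6 and aryllithium 8 loses LiF on warming, either fluorine giving the same aryne 9 because 8 is symmetric. The remaining fluorine, a sigma acceptor next to one aryne carbon, polarises the triple bond so that the nucleophilic CH2 terminus of 7 attacks the remote aryne carbon (future C1) and the charge builds up on the carbon next to fluorine (future C6). This aryl anion then collapses onto the diethoxycarbenium carbon, a 4-exo-trig closure that completes a formal [2+2] cycloaddition and forms the bond between C6 and the future lactone carbonyl carbon. The closest known reaction type is the regioselective [2+2] cycloaddition of 3-alkoxy- and 3-halobenzynes with ketene acetals, which gives benzocyclobutenone acetals whose acetal carbon lies next to the heteroatom-bearing carbon. No stereocentre is formed. The step needs site-selective lithiation (secured by the two flanking fluorines), one orientation of addition (secured by the remaining fluorine, which outweighs the remote methoxy group) and capture of 9 by 7 rather than by 8 (secured by slow inverse addition of 8 to excess 7).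

**Step 4**
Reactants: 10 7,7-diethoxy-5-fluoro-3-methoxybicyclo[4.2.0]octa-1,3,5-triene
Product: 12 7,7-diethoxy-5-fluoro-3-methoxybicyclo[4.2.0]octa-1,3,5-triene-4-carbaldehyde, via 4-lithio acetal 11 (not isolated)
Conditions: LiN(iPr)2 (1.1 equiv), THF, −78 °C; DMF, −78 °C; then H2O
Reagents that add atoms: N,N-dimethylformamide, CN(C)C=O
Why: Directed ortho-metalation followed by formylation with DMF should take place at C4, the only C–H flanked by fluorine and methoxy, and the ortho-fluoroaryllithium is stable at −78 °C.

**Step 5**
Reactants: 5 6-hydroxy-7-methoxy-2,2,5-trimethylchroman-4-one; 12 7,7-diethoxy-5-fluoro-3-methoxybicyclo[4.2.0]octa-1,3,5-triene-4-carbaldehyde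
Product: 13 7,7-diethoxy-3-methoxy-5-[(7-methoxy-2,2,5-trimethyl-4-oxochroman-6-yl)oxy]bicyclo[4.2.0]octa-1,3,5-triene-4-carbaldehyde
Conditions: Cs2CO3 (1.5 equiv), DMSO, 90 °C
Reagents that add atoms: none
Why: Nucleophilic aromatic substitution of the fluoride, activated by the ortho formyl group, should tolerate the hindered phenoxide because attack is perpendicular to ring A and the fused four-membered ring bends its acetal carbon away from C5, while the acetal keeps the strained ketone out of reach and the C7' methyl ether fixes which ring B oxygen becomes the ether.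

**Step 6**
Reactants: 13 7,7-diethoxy-3-methoxy-5-[(7-methoxy-2,2,5-trimethyl-4-oxochroman-6-yl)oxy]bicyclo[4.2.0]octa-1,3,5-triene-4-carbaldehyde
Product: 14 3-hydroxy-5-[(7-hydroxy-2,2,5-trimethyl-4-oxochroman-6-yl)oxy]-7-oxobicyclo[4.2.0]octa-1,3,5-triene-4-carbaldehyde
Conditions: BBr3 (6 equiv), CH2Cl2, −78 to 0 °C; then H2O/THF, rt
Reagents that add atoms: water, O
Why: Lewis acid cleavage of aryl methyl ethers by BBr3, helped at C3 by chelation to the formyl oxygen, should free both phenols, and the acidic aqueous work-up should hydrolyse the acetal to the ketone.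

**Step 7**
Reactants: 14 3-hydroxy-5-[(7-hydroxy-2,2,5-trimethyl-4-oxochroman-6-yl)oxy]-7-oxobicyclo[4.2.0]octa-1,3,5-triene-4-carbaldehyde
Product: 16 mollicellin A, via hemiketal alkoxide 15 (not isolated)
Conditions: DBU (0.3 equiv), MeCN (0.01 M), 40 °C; dilute HCl work-up
Reagents that add atoms: none
Why: This is the base-induced cleavage of a benzocyclobutenone by an oxygen nucleophile to an ortho-toluate, run intramolecularly: the C7' phenoxide adds to the strained ketone, alkoxide 15 undergoes oxyanion-accelerated electrocyclic opening of the C(=O)–CH2 bond (favoured because the resulting dienolate is conjugated with the new lactone carbonyl and the para formyl group), and protonation gives the C1 methyl group and the seven-membered lactone.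

**Compound list**
1 | 2-methoxy-6-methylphenol | COc1cccc(C)c1O | starting material
2 | 2-methoxy-6-methyl-1,4-benzoquinone | COC1=CC(=O)C=C(C)C1=O | intermediate
3 | 2-methoxy-6-methylbenzene-1,4-diol | COc1cc(O)cc(C)c1O | intermediate
4 | 3-methylbut-2-enoic acid | CC(C)=CC(=O)O | starting material
5 | 6-hydroxy-7-methoxy-2,2,5-trimethylchroman-4-one | COc1cc2OC(C)(C)CC(=O)c2c(C)c1O | intermediate
6 | 3,5-difluoroanisole | COc1cc(F)cc(F)c1 | starting material
7 | 1,1-diethoxyethene | C=C(OCC)OCC | starting material
8 | 2,6-difluoro-4-methoxyphenyllithium | [Li]c1c(F)cc(OC)cc1F | intermediate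
9 | 3-fluoro-5-methoxybenzyne | COC1=CC#CC(F)=C1 | intermediate
10 | 7,7-diethoxy-5-fluoro-3-methoxybicyclo[4.2.0]octa-1,3,5-triene | CCOC1(OCC)Cc2cc(OC)cc(F)c21 | intermediate
11 | 4-lithio derivative of 10 | CCOC1(OCC)Cc2cc(OC)c([Li])c(F)c21 | intermediate
12 | 7,7-diethoxy-5-fluoro-3-methoxybicyclo[4.2.0]octa-1,3,5-triene-4-carbaldehyde | CCOC1(OCC)Cc2cc(OC)c(C=O)c(F)c21 | intermediate
13 | diaryl ether acetal (ring A C5–O–C6' ring B; both phenols as methyl ethers) | CCOC1(OCC)Cc2cc(OC)c(C=O)c(Oc3c(OC)cc4OC(C)(C)CC(=O)c4c3C)c21 | intermediate
14 | bisphenol benzocyclobutenone | O=C1Cc2cc(O)c(C=O)c(Oc3c(O)cc4OC(C)(C)CC(=O)c4c3C)c21 | intermediate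
15 | hemiketal alkoxide from addition of the C7' oxygen to the four-ring ketone (racemic, transient stereocentre) | [O-]C12Cc3cc(O)c(C=O)c(Oc4c(C)c5C(=O)CC(C)(C)Oc5cc4O1)c32 | intermediate
16 | mollicellin A | Cc1cc(O)c(C=O)c2c1C(=O)Oc1cc3c(c(C)c1O2)C(=O)CC(C)(C)O3 | target

Total step count: 7. Longest linear sequence: 5 steps (1, 2, 5, 6, 7 or 3, 4, 5, 6, 7).

**Steps most likely to fail**

Step 3. The aryne may be consumed by unreacted aryllithium faster than by the ketene acetal, and the orientation of addition may erode. The fallback sets out from 5 and comes back at 16.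
- Commercial 2,6-difluoro-4-methylbenzaldehyde with one equivalent of NaOMe in MeOH gives 2-fluoro-6-methoxy-4-methylbenzaldehyde F1.
- NBS in MeCN should brominate F1 para to the methoxy group to give 3-bromo-2-fluoro-6-methoxy-4-methylbenzaldehyde F2.
- SNAr of F2 with 5 (Cs2CO3, DMSO) gives bromo diaryl ether F3, and BBr3 gives bromo bisphenol F4.
- Carbonylative ring closure (Pd(OAc)2, Xantphos, CO 1 atm, Et3N, toluene, 90 °C) joins C6 to the carbonyl carbon and gives 16.

Step 7. A weakly nucleophilic phenoxide may add too slowly to a ketone whose electrophilicity is lowered once the C3 phenol is deprotonated. The opened dienolate may also condense intermolecularly with formyl groups. The fallback sets out from 14 and comes back at 16. Aqueous NaOH in THF opens the four-membered ring intermolecularly to seco acid F5. Carbodiimide lactonisation (DCC, toluene, high dilution), the usual closure of depsidone lactones, then closes F5 to 16.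

Step 5. Substitution may be slow at a carbon flanked on both sides and attacked by a doubly ortho-substituted phenoxide, and the aldehyde may degrade at the temperature needed. The fallback sets out from 12 and 5 and comes back at 16.
- Aqueous HCl in THF converts 12 into keto aldehyde F6, and BBr3 converts 5 into catechol F7.
- With K2CO3 in MeCN the more acidic 7-OH of F7 should open the four-membered ring of F6 to depside F8.
- The 6-phenoxide of F8 then closes the ether bond by intramolecular SNAr at a C–F carbon now flanked by an ester and a formyl group, giving O-methylmollicellin A F9.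
- BCl3 (CH2Cl2, −20 °C) cleaves the methyl ether next to the formyl group to give 16.

**Further compounds**
F1 | step 3 | 2-fluoro-6-methoxy-4-methylbenzaldehyde | COc1cc(C)cc(F)c1C=O
F2 | step 3 | 3-bromo-2-fluoro-6-methoxy-4-methylbenzaldehyde | COc1cc(C)c(Br)c(F)c1C=O
F3 | step 3 | bromo diaryl ether | COc1cc(C)c(Br)c(Oc2c(OC)cc3OC(C)(C)CC(=O)c3c2C)c1C=O
F4 | step 3 | bromo bisphenol | Cc1cc(O)c(C=O)c(Oc2c(O)cc3OC(C)(C)CC(=O)c3c2C)c1Br
F5 | step 7 | seco acid | Cc1cc(O)c(C=O)c(Oc2c(O)cc3OC(C)(C)CC(=O)c3c2C)c1C(=O)O
F6 | step 5 | keto aldehyde | COc1cc2CC(=O)c2c(F)c1C=O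
F7 | step 5 | catechol | Cc1c(O)c(O)cc2OC(C)(C)CC(=O)c12
F8 | step 5 | depside | COc1cc(C)c(C(=O)Oc2cc3OC(C)(C)CC(=O)c3c(C)c2O)c(F)c1C=O
F9 | step 5 | O-methylmollicellin A | COc1cc(C)c2C(=O)Oc3cc4OC(C)(C)CC(=O)c4c(C)c3Oc2c1C=O
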